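All runs were computed with made-up constants; scatter was added.

We have a closed, stirred vessel in which a chain started by the initiator turns substrate, the limiting reagent, and partner into target. We must decide how much initiator to charge when the vessel is opened at 50 min.

in all of them: substrate 0.078 M; partner 0.234 M
- grey: initiator 0.30 mM; run made earlier
- green: initiator 1.7 mM; run made earlier
- dusk: initiator 0.40 mM; time 50 min
- winter: initiator 0.80 mM; time 50 min
- noon: initiator 2.0 mM; time 50 min

| run | time / min | target / % | substrate / % |
|---|---|---|---|
| grey | 2.00 | 8 | 93 |
| grey | 3.00 | 10 | 89 |
| grey | 5.00 | 14 | 85 |
| grey | 8.00 | 25 | 77 |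
| grey | 10.0 | 28 | 69 |
| grey | 15.0 | 38 | 53 |
| grey | 25.0 | 49 | 34 |
| green | 1.33 | 12 | 90 |
| green | 4.00 | 27 | 65 |
| green | 8.00 | 48 | 44 |
| green | 10.0 | 54 | 33 |
| green | 15.0 | 71 | 13 |
| green | 20.0 | 74 | 0 |
| green | 25.0 | 63 | 1 |

(readings scatter by 2 percentage points)

* amount of target at the end, in percent of the substrate charged for dusk, winter, noon, in this order
* how that number moves from the first to the last of them (rises all the way / hardly changes / rises, then falls / falls, then rises / falls all the way)

- percentages count the substrate that a species holds: one ended chains A counts as two
- candidate steps: initiator -> 2 initiating radical; substrate + initiating radical -> chain carrier; partner + chain carrier -> target + initiating radical; 2 chain carrier -> ended chains A; 2 initiating radical -> ended chains B; target <-> isomer of the product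
- "hardly changes" means that all values lie within two and a half points (for a concentration: within two and a half percent of the largest)

More initiator empties the substrate sooner, but target does not stay. In the green run, target plus substrate has fallen to 64.0 % of the charge by 25.0 min, and we read the missing part as target turned into isomer of the product. If the sum falls at a constant k times target, then k is the sum's loss divided by the area under the target curve. That area is 13.3 min in fractions of the charge, so the leak constant, the first-order rate at which target is lost, reads 0.0271 min⁻¹, a time constant of 36.9 min.

Next comes the feed. Call τ the emptying time, the time the run's average rate needs for the whole substrate charge. Green gives 14.9 min and grey 37.9 min. Their ratio of 2.54 lies near 2.38, the square root of the initiator ratio, so we scale τ from green that way: 30.8 min for dusk, 21.8 min for winter and 13.8 min for noon.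

An even feed over τ into a leaking tank integrates in closed form: at time T, after the feed has ended, target is exp(−kT)·(exp(kτ) − 1)/(kτ). We reckon 40.3 %, 35.2 % and 31.3 % of the charge. Slow feeding keeps target younger at the reading, so we charge dusk's 0.40 mM.

The forecast gave 39 %, 37 % and 32 %, falls all the way, noting “Dusk and winter are close”.

The flasks give 41.2 %, 35.8 % and 31.6 %: falls all the way.

    initiator → 2 initiating radical (k = 0.00955 min⁻¹)
    substrate + initiating radical → chain carrier (k = 54200 L mol⁻¹ s⁻¹)
    partner + chain carrier → target + initiating radical (k = 10500 L mol⁻¹ s⁻¹)
    2 chain carrier → ended chains A (k = 1.40 × 10⁸ L mol⁻¹ s⁻¹)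
    2 initiating radical → ended chains B (k = 2.00 × 10⁷ L mol⁻¹ s⁻¹)
    target ⇌ isomer of the product (K = 20.6, k = 0.0282 min⁻¹)

The step from target to isomer of the product is the main reason for the loss: noon without it ends at 99.5 % target, and with it at 31.6 %. The leak constant carries over to noon's second half. At 25.0 min noon holds 60.9 % target and 0.169 % substrate, so hardly any substrate remains to feed it, and 0.0271 min⁻¹ predicts 30.9 % at the reading, where the flask holds 31.6 %.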